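**Target:** (2E)-3-[(2R,3S)-2-(4-hydroxy-3-methoxyphenyl)-3-(hydroxymethyl)-7-methoxy-2,3-dihydro-1-benzofuran-5-yl]prop-2-enoic acid. The SMILES reads as C2 = R, C3 = S, i.e. the 2,3-trans isomer, with an E acrylic acid.

**Assumption:** a one-pot reagent sequence with a single work-up (steps 2, 4, 5, 7) counts as one step.

## Retrosynthetic overview

1. Target 14 ⇐ Heck coupling of acrylic acid with the 5-bromo-dihydrobenzofuran 12.
2. 12 ⇐ acid-mediated O1–C2 closure of diol 11 through a p-quinone methide; this is the only ring formed, and the lactate-derived C3 dictates 2,3-trans.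
3. 11 ⇐ aryl Grignard (from 10) + lactol 8, which comes from ozonolysis of the propenyl group of phenol 7.
4. 7 ⇐ aromatic Claisen [3,3] rearrangement of the (R,E)-allyl aryl ether 6; this forms the C3a–C3 bond and transfers chirality from C–O to the C3 stereocentre.
5. 6 ⇐ 4-bromo-2-methoxyphenol + ethyl (S)-lactate (Mitsunobu inversion, then two-carbon homologation). Both arenes are purchased.

## Route

**Step 1**
Reactants: 1, 4-bromo-2-methoxyphenol; 2, ethyl (S)-lactate
Product: 3, ethyl (2R)-2-(4-bromo-2-methoxyphenoxy)propanoate
Conditions: PPh3, DIAD, THF, 0 °C → rt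
Reagents that add atoms: none (both partners are the reactants)
Why: Mitsunobu etherification of a phenol (pKa ≈ 10) proceeds by clean SN2 inversion at the lactate carbinol, so (S)-lactate gives the (R)-aryl ether.

**Step 2**
Reactants: 3; 4, triethyl phosphonoacetate
Product: 5, ethyl (2E,4R)-4-(4-bromo-2-methoxyphenoxy)pent-2-enoate
Conditions: DIBAL-H (1.05 equiv), CH2Cl2, −78 °C; then NaH/(EtO)2P(O)CH2CO2Et (premixed in THF), −78 °C → rt; minor Z isomer removed on silica
Reagents that add atoms: triethyl phosphonoacetate, CCOC(=O)CP(=O)(OCC)OCC
Why: One-pot partial reduction/Horner–Wadsworth–Emmons olefination; the chelated aluminium hemiacetal releases the α-aryloxy aldehyde only as it is consumed, so C4 is not racemised, and the HWE is E-selective.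

**Step 3**
Reactants: 5
Product: 6, (2E,4R)-4-(4-bromo-2-methoxyphenoxy)pent-2-en-1-ol
Conditions: DIBAL-H (2.3 equiv), CH2Cl2, −78 → −20 °C; Rochelle salt work-up
Reagents that add atoms: none
Why: 1,2-reduction of the enoate to the allylic alcohol; the aryl bromide, aryl ether and stereocentre are untouched.

**Step 4**
Reactants: 6
Product: 7, 4-bromo-2-[(2S,3E)-1-hydroxypent-3-en-2-yl]-6-methoxyphenol
Conditions: BSA (3 equiv), PhNEt2, 170–180 °C, sealed tube, Ar; then K2CO3, MeOH, rt in the work-up
Reagents that add atoms: none (the transient TMS groups are removed in the work-up)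
Why: Aromatic Claisen rearrangement to the only free ortho position. In the chair transition state with the C1 methyl pseudo-equatorial, the (R) C–O centre is transferred suprafacially to the new (S) benzylic centre and the propenyl group forms E. In-situ silylation of the alcohol and the new phenol suppresses the abnormal Claisen pathway.

**Step 5**
Reactants: 7
Product: 8, (3S)-5-bromo-3-(hydroxymethyl)-7-methoxy-2,3-dihydro-1-benzofuran-2-ol (anomer mixture)
Conditions: O3 (1.0 equiv, Sudan III end point), CH2Cl2/MeOH 4:1, −78 °C; then Me2S, −78 °C → rt; used crude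
Reagents that add atoms: ozone, O=[O+][O-]
Why: Ozonolysis of the disubstituted alkene (faster than attack on the bromophenol ring) gives the aldehyde, which is trapped at once by the ortho phenol as the five-membered lactol. This masks the epimerisable α-aryl aldehyde under neutral conditions.

**Step 6**
Reactants: 1; 9, chloromethyl methyl ether
Product: 10, 4-bromo-2-methoxy-1-(methoxymethoxy)benzene
Conditions: MOMCl, i-Pr2NEt, CH2Cl2, 0 °C → rt
Reagents that add atoms: MOMCl, COCCl
Why: O-alkylation of the phenol; the MOM acetal survives Grignard formation and is removed by the acid of step 8 at no extra step.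

**Step 7**
Reactants: 8; 10 (as its Grignard reagent)
Product: 11, (1RS,2S)-2-(5-bromo-2-hydroxy-3-methoxyphenyl)-1-[3-methoxy-4-(methoxymethoxy)phenyl]propane-1,3-diol (epimers at C1)
Conditions: 10, Mg (I2 cat.), THF, 45 °C → ArMgBr (4 equiv); add 8 in THF, −40 → 0 °C; aq. NH4Cl
Reagents that add atoms: 3-methoxy-4-(methoxymethoxy)phenylmagnesium bromide, COCOc1ccc([Mg]Br)cc1OC
Why: Grignard 1,2-addition. Two equivalents deprotonate the lactol and the alcohol, the lactolate opens to the phenoxide-aldehyde, and a third equivalent adds. The polyanionic substrate resists α-deprotonation, so C2 stays S, and the substrate's aryl bromide is inert to ArMgBr. The new carbinol centre is reset in step 8, so its configuration is irrelevant.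

**Step 8**
Reactants: 11
Product: 12, [(2R,3S)-5-bromo-2-(4-hydroxy-3-methoxyphenyl)-7-methoxy-2,3-dihydro-1-benzofuran-3-yl]methanol
Conditions: 3 M aq. HCl, MeOH/THF, 45 °C
Reagents that add atoms: none
Why: Acid removes the MOM group, and the p-hydroxybenzylic alcohol ionises to a protonated p-quinone methide that the ortho phenol traps (5-exo oxa-Michael cyclisation). The closure is reversible, so both carbinol epimers converge on the thermodynamic 2,3-trans ring, and C2 (R) is set by C3 (S).

**Step 9**
Reactants: 12; 13, acrylic acid
Product: 14, the target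
Conditions: Pd(OAc)2 (5 mol%), P(o-tol)3 (15 mol%), Et3N (4 equiv), degassed DMF, 90 °C; then 1 M HCl to pH 3
Reagents that add atoms: acrylic acid, C=CC(=O)O
Why: Mizoroki–Heck coupling; syn-insertion and β-hydride elimination give the E-cinnamic acid. The free phenol, alcohol and acid are tolerated, and neither stereocentre is touched.

## Compound list

1 | 4-bromo-2-methoxyphenol | COc1cc(Br)ccc1O | starting material
2 | ethyl (S)-lactate | C[C@H](O)C(=O)OCC | starting material (sole source of chirality)
3 | ethyl (2R)-2-(4-bromo-2-methoxyphenoxy)propanoate | C[C@@H](Oc1ccc(Br)cc1OC)C(=O)OCC | intermediate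
4 | triethyl phosphonoacetate | CCOC(=O)CP(=O)(OCC)OCC | starting material
5 | ethyl (2E,4R)-4-(4-bromo-2-methoxyphenoxy)pent-2-enoate | C[C@@H](Oc1ccc(Br)cc1OC)/C=C/C(=O)OCC | intermediate
6 | (2E,4R)-4-(4-bromo-2-methoxyphenoxy)pent-2-en-1-ol | C[C@@H](Oc1ccc(Br)cc1OC)/C=C/CO | intermediate
7 | 4-bromo-2-[(2S,3E)-1-hydroxypent-3-en-2-yl]-6-methoxyphenol | C/C=C/[C@H](CO)c1cc(Br)cc(OC)c1O | intermediate
8 | (3S)-5-bromo-3-(hydroxymethyl)-7-methoxy-2,3-dihydro-1-benzofuran-2-ol (anomer mixture) | OC[C@@H]1c2cc(Br)cc(OC)c2OC1O | intermediate
9 | chloromethyl methyl ether | COCCl | starting material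
10 | 4-bromo-2-methoxy-1-(methoxymethoxy)benzene | COCOc1ccc(Br)cc1OC | intermediate
11 | (1RS,2S)-2-(5-bromo-2-hydroxy-3-methoxyphenyl)-1-[3-methoxy-4-(methoxymethoxy)phenyl]propane-1,3-diol | OC[C@@H](C(O)c1ccc(OCOC)c(OC)c1)c1cc(Br)cc(OC)c1O | intermediate
12 | [(2R,3S)-5-bromo-2-(4-hydroxy-3-methoxyphenyl)-7-methoxy-2,3-dihydro-1-benzofuran-3-yl]methanol | COc1cc([C@@H]2Oc3c(OC)cc(Br)cc3[C@H]2CO)ccc1O | intermediate
13 | acrylic acid | C=CC(=O)O | starting material
14 | (2E)-3-[(2R,3S)-2-(4-hydroxy-3-methoxyphenyl)-3-(hydroxymethyl)-7-methoxy-2,3-dihydro-1-benzofuran-5-yl]prop-2-enoic acid | COc1cc([C@@H]2Oc3c(OC)cc(/C=C/C(=O)O)cc3[C@H]2CO)ccc1O | target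

## Step count

- Total steps: 9.
- Longest linear sequence: 8 (steps 1–5, 7, 8, 9); step 6 is a one-step side branch.

## Steps most likely to fail

1. **Step 4 (Claisen).** A few percent of the Z-propenyl product, formed through the chair with axial methyl, has the opposite C3 configuration and lowers the ee after ozonolysis; abnormal Claisen is a second risk. The ee should be checked by chiral HPLC at 7 or 12, and 12 recrystallised if needed. Fallback: build the (S,Z)-allyl ether instead, from methyl (R)-lactate by Mitsunobu, DIBAL, Z-selective Ando or Still–Gennari olefination and DIBAL. A(1,3) strain from the Z substituent then allows only one chair and gives the same (S,E)-phenol 7.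

2. **Step 7 (Grignard on lactol 8).** The basic reagent could enolise the α-aryl aldehyde, or 8 could dehydrate to the achiral benzofuran; either destroys C3. Fallback: form the C2–aryl bond without a basic organometallic, by Ni/Cr-mediated (Nozaki–Hiyama–Kishi) coupling of 8 with the aryl iodide analogue of 10, which tolerates the free OH groups.

3. **Step 9 (Heck on unprotected 12).** The electron-rich bromide is sluggish, and hot amine base could open the p-hydroxyphenyl dihydrobenzofuran through its quinone methide. Fallback: move the coupling ahead of ring closure. Heck-couple diol 11 with tert-butyl acrylate, then use one acid treatment (TFA or HCl/dioxane) to cleave the MOM group and the tert-butyl ester and close the trans ring, so the free phenolic dihydrobenzofuran never meets hot base. The step count is unchanged.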